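The earlier runs and the new flask stem from a simulated flask with made-up constants.

0.500 equiv of coupling partner stands against the substrate in the flask, so coupling partner is the limiting reagent. If each target takes one coupling partner, the balance of that reagent gives the partner ceiling C, the equivalents charged read as a percentage of the substrate charged: here C = 50.0%.

| setting | noon | dawn | flask |
|---|---|---|---|
| substrate | 0.067 M | 0.15 M | 0.10 M |
| coupling partner | 0.50 equiv | 0.50 equiv | 0.500 equiv |
| remark | run made earlier | run made earlier |  |
| time |  |  | 2.5 d |

| run | time / h | target / % | substrate / % |
|---|---|---|---|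
| noon | 2.50 | 17 | 83 |
| noon | 5.00 | 38 | 61 |
| noon | 10.0 | 50 | 49 |
| noon | 20.0 | 47 | 52 |
| noon | 40.0 | 46 | 50 |
| dawn | 2.50 | 43 | 57 |
| dawn | 5.00 | 48 | 51 |
| dawn | 10.0 | 50 | 51 |
| dawn | 20.0 | 48 | 47 |
| dawn | 40.0 | 46 | 49 |

(scatter of a reading: 1.5 percentage points)



* the moment within 2.5 d at which there is most target
* the amount of target, in percent of the substrate charged, at that time

The noon and dawn runs look nearly the same, both with 0.50 equiv of coupling partner, but the substrate starts at 0.067 M in noon and 0.15 M in dawn. Dawn is quicker, with 43% of target at 2.50 h against 17% in noon. At 10.0 h, though, noon reads 50% and dawn 50%. Both readings stand level with the ceiling C that the two runs share, but each carries the scatter of a reading. By 40.0 h the readings have sagged to 46% and 46%, against a scatter of 1.5 percentage points.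

The reckoning here: the flask, at 0.10 M, lies between the two runs and has the same ceiling, 50.0%, so its target should top just below that figure. The forecast gives 49% at 0.45 d, on the ground that “The peak comes where formation falls to this loss rate”.

The flask gives 48.9% at 0.413 d, which is 1.1 points below C.

    substrate + coupling partner + released group → target + 2 released group (k = 6.80 M⁻² min⁻¹)
    substrate + coupling partner → target + released group (k = 0.0170 M⁻¹ min⁻¹)
    target → over-reaction product (k = 3.70 × 10⁻⁵ min⁻¹)
    crystals ⇌ released group, rate k4*(cs4 - [released group]) while solid is left; crystals form when [released group] > cs4 (solubility = 23.0 mM, k = 0.130 min⁻¹)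

At 0.0713 d in the flask, the step that takes up released group used coupling partner 10 times as fast as the plain step did. By 0.413 d coupling partner was down to 0.416% of its charge, and afterwards target turned slowly into over-reaction product, leaving 44.0% of target and 6.04% of over-reaction product at 2.50 d. The neighbouring flask with 0.850 equiv of coupling partner has C = 85.0% and reaches a best of 81.3%, with 74.8% of target at 2.50 d.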